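**Retrosynthetic overview**
1. Ester C–O bond: target ⇒ fragment A (bicyclic C2 alcohol, C7 hydroxyl as TBS ether) + fragment B ((2E,4E,6S)-dienoic acid, tertiary hydroxyl as TES ether); Yamaguchi esterification, then global desilylation.
2. Fragment A ⇒ C7–O by Rubottom oxidation, C3=C4 by Saegusa–Ito oxidation, C2–OH by hydride reduction of an octalenedione.
3. Ring B ⇒ intramolecular aldol condensation of a 1,5-diketone, itself from Michael addition of a chiral imine to methyl vinyl ketone (sets the quaternary centre).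
4. Ring A comes from 4-(2-hydroxyethoxy)phenol: oxidative dearomatization, copper-catalysed asymmetric methyl conjugate addition (first stereocentre), methylation, hydrogenation.
5. Fragment B ⇒ Wittig and cross-metathesis from (S)-3-methylpent-1-en-3-ol, made by Sharpless epoxidation of (E)-3-methylpent-2-en-1-ol. Ring order: ring A (steps 1–4), then ring B (step 6).

Assumption: the (S,R,R)-phosphoramidite/copper catalyst is taken to add methyl to dienone 2 with the facial sense known for cyclohex-2-enone, and the matched amine in step 5 is taken from the known sense with 2-methylcyclohexanone (otherwise the enantiomeric ligand or amine is used).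

Locants in the Why lines are those of the target's bicycle: C1 (CHCH3), C2 (CH–O), C3=C4, C4a=C5, C6 (C=O), C7 (CHOH), C8, C8a (C–CH3). Compound names carry their own systematic locants.

**Fragment A**

Step 1
Reactants: 1 4-(2-hydroxyethoxy)phenol
Product: 2 1,4-dioxaspiro[4.5]deca-6,9-dien-8-one
Conditions: PhI(OAc)2 (1.1 equiv), MeCN, 0 °C to rt
Reagents that add atoms: none
Why: Oxidative dearomatization of the phenol by the hypervalent iodine reagent, with the tethered hydroxyl trapping the para carbon intramolecularly to give the spiro quinone monoketal (no stereocentre).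

Step 2
Reactants: 2
Product: 3 (R)-10-methyl-1,4-dioxaspiro[4.5]dec-6-en-8-one
Conditions: Me2Zn (1.5 equiv), Cu(OTf)2 (2 mol %), (S,R,R)-phosphoramidite [O,O'-(S)-1,1'-binaphthyl-2,2'-diyl N,N-bis((R)-1-phenylethyl)phosphoramidite] (4 mol %), toluene, −25 °C; aq. NH4Cl
Reagents that add atoms: dimethylzinc, C[Zn]C
Why: Copper-catalysed enantioselective conjugate addition desymmetrizes the prochiral dienone, the chiral phosphoramidite complex choosing one enantiotopic enone face and so setting the (R) methyl-bearing centre (C1), while the zinc dienolate formed cannot add a second time.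

Step 3
Reactants: 3
Product: 5 (9R,10R)-9,10-dimethyl-1,4-dioxaspiro[4.5]dec-6-en-8-one, via lithium dienolate 4 (not isolated)
Conditions: LiN(i-Pr)2 (1.1 equiv), THF, −78 °C; then MeI (1.5 equiv), −78 to −30 °C
Reagents that add atoms: iodomethane, CI
Why: The enone has a single enolizable carbon (future C8a), so kinetic enolate formation and SN2 methylation are regiospecific; the methyl enters trans to its neighbour, but this centre is re-formed in step 5.

Step 4
Reactants: 5
Product: 6 (6R,7R)-6,7-dimethyl-1,4-dioxaspiro[4.5]decan-8-one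
Conditions: H2 (1 atm), 10% Pd/C, EtOAc, rt
Reagents that add atoms: none
Why: Heterogeneous catalytic hydrogenation saturates the enone C=C once it has served as the regiocontrol element for step 3, leaving ketone, ketal and stereocentres untouched.

Step 5
Reactants: 6 (6R,7R)-6,7-dimethyl-1,4-dioxaspiro[4.5]decan-8-one; 7 (R)-1-phenylethylamine; 8 but-3-en-2-one
Product: 11 (6R,7R)-6,7-dimethyl-7-(3-oxobutyl)-1,4-dioxaspiro[4.5]decan-8-one, via ketimine 9 (not isolated), via keto imine 10 (not isolated)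
Conditions: 7 (1.1 equiv), toluene, reflux (Dean–Stark); then 8 (1.5 equiv), THF, rt to 40 °C; then 10% aq. AcOH, rt
Reagents that add atoms: water, O
Why: Aza-ene-type Michael addition of the more substituted secondary enamine tautomer of the chiral imine is regiospecific for the methyl-bearing carbon and occurs anti to the adjacent C1 methyl, a preference the (R)-amine reinforces, so the quaternary C8a centre is set with the two methyls cis.

Step 6
Reactants: 11
Product: 13 (4aR,5R)-6,6-(ethylenedioxy)-4a,5-dimethyl-4,4a,5,6,7,8-hexahydronaphthalen-2(3H)-one, via ketol 12 (not isolated)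
Conditions: NaOMe (0.5 equiv), MeOH, 60 °C
Reagents that add atoms: none
Why: Intramolecular aldol addition of the methyl-ketone enolate (C5) to the ring ketone (C4a) closes ring B as a six-membered ketol, and E1cB dehydration gives the conjugated octalone; the quaternary centre cannot epimerize and the ketal keeps C1 non-enolizable.

Step 7
Reactants: 13
Product: 14 (4aR,5R)-4a,5-dimethyl-4,4a,7,8-tetrahydronaphthalene-2,6(3H,5H)-dione
Conditions: 1 M aq. HCl, THF, 0 °C to rt, stopped at full conversion; crude used at once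
Reagents that add atoms: water, O
Why: Acid-catalysed ketal hydrolysis unmasks the saturated C2 ketone, and the short cold exposure limits enolization toward the adjacent C1 methine so that its (R) configuration is kept.

Step 8
Reactants: 14
Product: 15 (4aR,5R,6S)-6-hydroxy-4a,5-dimethyl-4,4a,5,6,7,8-hexahydronaphthalen-2(3H)-one
Conditions: LiBH(s-Bu)3 (L-Selectride, 1.05 equiv), THF, −78 °C; aq. NH4Cl
Reagents that add atoms: none
Why: Chemo- and diastereoselective ketone reduction by a bulky trialkylborohydride: the saturated C2 ketone reacts before the β,β-disubstituted enone, and hydride attacks equatorially, anti to the 1,3-related axial C8a methyl, giving the axial (S) alcohol cis to both methyls.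

Step 9
Reactants: 15
Product: 16 (1R,2S,8aR)-1,8a-dimethyl-2,6-bis[(triethylsilyl)oxy]-1,2,3,7,8,8a-hexahydronaphthalene
Conditions: TESOTf (2.6 equiv), Et3N (5 equiv), CH2Cl2, 0 °C to rt
Reagents that add atoms: triethylsilyl trifluoromethanesulfonate, CC[Si](CC)(CC)OS(=O)(=O)C(F)(F)F
Why: Soft enolization with silyl triflate and amine gives the thermodynamically preferred through-conjugated dienol silyl ether by γ-deprotonation at C4, and the hindered C2 hydroxyl is silylated in the same operation.

Step 10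
Reactants: 16
Product: 17 (4aR,5R,6S)-4a,5-dimethyl-6-[(triethylsilyl)oxy]-4,4a,5,6-tetrahydronaphthalen-2(3H)-one
Conditions: Pd(OAc)2 (1.1 equiv), MeCN, rt
Reagents that add atoms: none
Why: Saegusa–Ito oxidation: palladation of the dienol silyl ether at its γ carbon (C4) and syn β-hydride elimination of a C3 hydrogen install the C3=C4 alkene and return the ketone as the linearly conjugated dienone.

Step 11
Reactants: 17
Product: 19 (1R,2S,8aR)-6-[(tert-butyldimethylsilyl)oxy]-1,8a-dimethyl-2-[(triethylsilyl)oxy]-1,2,8,8a-tetrahydronaphthalene, via lithium enolate 18 (not isolated)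
Conditions: LiN(i-Pr)2 (1.2 equiv), THF, −78 °C; then TBSOTf (1.3 equiv), −78 to 0 °C
Reagents that add atoms: tert-butyldimethylsilyl trifluoromethanesulfonate, CC(C)(C)[Si](C)(C)OS(=O)(=O)C(F)(F)F
Why: Kinetic deprotonation of the dienone at its only α' position (C7) and O-silylation give the cross-conjugated silyl enol ether needed for α'-oxygenation.

Step 12
Reactants: 19
Product: 21 (3R,4aR,5R,6S)-3-[(tert-butyldimethylsilyl)oxy]-4a,5-dimethyl-6-[(triethylsilyl)oxy]-4,4a,5,6-tetrahydronaphthalen-2(3H)-one, via silyloxy epoxide 20 (not isolated)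
Conditions: mCPBA (1.05 equiv), NaHCO3, CH2Cl2, −20 °C to rt
Reagents that add atoms: 3-chloroperoxybenzoic acid, OOC(=O)c1cccc(Cl)c1
Why: Rubottom oxidation: the peracid epoxidizes the electron-rich silyl enol ether on the face anti to the pseudoaxial C8a methyl, and the silyloxy epoxide opens with 1,4-silyl migration to give the equatorial (R) C7 silyloxy ketone directly.

Step 13
Reactants: 21
Product: 22 (3R,4aR,5R,6S)-3-[(tert-butyldimethylsilyl)oxy]-6-hydroxy-4a,5-dimethyl-4,4a,5,6-tetrahydronaphthalen-2(3H)-one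
Conditions: PPTS (0.2 equiv), MeOH/CH2Cl2 (1:4), 0 °C
Reagents that add atoms: none
Why: Acid-catalysed methanolysis cleaves the triethylsilyl ether roughly two orders of magnitude faster than the tert-butyldimethylsilyl ether, freeing only the C2 hydroxyl.

**Fragment B**

Step 14
Reactants: 23 ethyl but-2-ynoate
Product: 24 ethyl (E)-3-methylpent-2-enoate
Conditions: EtMgBr (1.5 equiv), CuBr·SMe2 (1.5 equiv), THF, −40 °C; then 23, −78 °C; MeOH then aq. NH4Cl at −78 °C
Reagents that add atoms: ethylmagnesium bromide, CC[Mg]Br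
Why: Syn-carbocupration of the ynoate by the ethylcopper reagent at low temperature and protonation with retention place ethyl and hydrogen cis across the former triple bond, giving the (E)-trisubstituted enoate.

Step 15
Reactants: 24
Product: 25 (E)-3-methylpent-2-en-1-ol
Conditions: i-Bu2AlH (2.2 equiv), CH2Cl2, −78 to 0 °C; aq. potassium sodium tartrate
Reagents that add atoms: none
Why: 1,2-Hydride reduction of the conjugated ester to the allylic alcohol with retention of alkene geometry.

Step 16
Reactants: 25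
Product: 26 [(2S,3S)-3-ethyl-3-methyloxiran-2-yl]methanol
Conditions: Ti(O-i-Pr)4 (10 mol %), L-(+)-diethyl tartrate (12 mol %), t-BuOOH (2 equiv, in decane), 4 Å MS, CH2Cl2, −20 °C
Reagents that add atoms: tert-butyl hydroperoxide, CC(C)(C)OO
Why: Sharpless asymmetric epoxidation: the titanium–L-(+)-tartrate catalyst delivers oxygen to the same face as with geraniol (same substitution pattern), giving the (2S,3S) epoxide and thereby fixing the tertiary C–O stereocentre.

Step 17
Reactants: 26
Product: 27 (2R,3S)-3-ethyl-2-(iodomethyl)-3-methyloxirane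
Conditions: PPh3 (1.3 equiv), I2 (1.3 equiv), imidazole (2.6 equiv), Et2O/MeCN (3:1), 0 °C
Reagents that add atoms: iodine, II
Why: Appel-type iodination replaces the primary hydroxyl by iodide through SN2 attack on the oxyphosphonium, leaving the epoxide and its configuration intact (the C2 descriptor changes by priority only).

Step 18
Reactants: 27
Product: 28 (S)-3-methylpent-1-en-3-ol
Conditions: Zn dust (3 equiv), AcOH (2 equiv), MeOH, 0 °C to rt; volatile product extracted into CH2Cl2 and used as a titrated solution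
Reagents that add atoms: none
Why: Zinc insertion into the C–I bond and β-elimination with epoxide opening (reductive ring-opening of a 2,3-epoxy iodide) give the transposed tertiary allylic alcohol; the tertiary C–O bond is never broken, so the (S) configuration is retained.

Step 19
Reactants: 28 (S)-3-methylpent-1-en-3-ol; 29 (E)-but-2-enal
Product: 30 (2E,4S)-4-hydroxy-4-methylhex-2-enal
Conditions: second-generation Hoveyda–Grubbs catalyst [RuCl2(H2IMes)(=CH-C6H4-2-O-i-Pr)] (3 mol %), 29 (5 equiv), CH2Cl2, 40 °C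
Reagents that add atoms: none
Why: Olefin cross-metathesis of the terminal alkene with excess crotonaldehyde, driven by loss of propene, gives the (E)-enal under thermodynamic control without touching the carbinol stereocentre.

Step 20
Reactants: 30 (2E,4S)-4-hydroxy-4-methylhex-2-enal; 31 ethyl (triphenylphosphoranylidene)acetate
Product: 32 ethyl (2E,4E,6S)-6-hydroxy-6-methylocta-2,4-dienoate
Conditions: 31 (1.2 equiv), CH2Cl2, rt
Reagents that add atoms: none
Why: Wittig olefination with the stabilized ylide forms the new C2=C3 bond with E geometry, completing the (2E,4E)-dienoate.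

Step 21
Reactants: 32
Product: 33 ethyl (2E,4E,6S)-6-methyl-6-[(triethylsilyl)oxy]octa-2,4-dienoate
Conditions: TESOTf (1.3 equiv), 2,6-lutidine (2 equiv), CH2Cl2, −78 to 0 °C
Reagents that add atoms: triethylsilyl trifluoromethanesulfonate, CC[Si](CC)(CC)OS(=O)(=O)C(F)(F)F
Why: Silylation of the hindered tertiary alcohol with the silyl triflate masks it for the esterification; no stereochemical change.

Step 22
Reactants: 33
Product: 34 (2E,4E,6S)-6-methyl-6-[(triethylsilyl)oxy]octa-2,4-dienoic acid
Conditions: LiOH·H2O (3 equiv), THF/MeOH/H2O (3:1:1), rt; 1 M HCl to pH 4 at 0 °C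
Reagents that add atoms: lithium hydroxide, [Li+].[OH-]
Why: Saponification (acyl–oxygen ester hydrolysis) frees the dienoic acid, the tertiary silyl ether being stable to base and to the brief mild acidification.

**Union**

Step 23
Reactants: 22 (3R,4aR,5R,6S)-3-[(tert-butyldimethylsilyl)oxy]-6-hydroxy-4a,5-dimethyl-4,4a,5,6-tetrahydronaphthalen-2(3H)-one; 34 (2E,4E,6S)-6-methyl-6-[(triethylsilyl)oxy]octa-2,4-dienoic acid
Product: 36 (1R,2S,7R,8aR)-7-[(tert-butyldimethylsilyl)oxy]-1,8a-dimethyl-6-oxo-1,2,6,7,8,8a-hexahydronaphthalen-2-yl (2E,4E,6S)-6-methyl-6-[(triethylsilyl)oxy]octa-2,4-dienoate, via mixed anhydride 35 (not isolated)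
Conditions: 34 (1.5 equiv), 2,4,6-trichlorobenzoyl chloride (1.5 equiv), Et3N (2 equiv), THF, rt; then 22, DMAP (2 equiv), toluene, rt to 40 °C
Reagents that add atoms: none
Why: Yamaguchi esterification: DMAP attacks the dienoyl carbonyl of the mixed anhydride and the acylpyridinium acylates the hindered axial C2 alcohol with retention at C2, the C7 hydroxyl being blocked as its TBS ether.

Step 24
Reactants: 36
Product: 37 (1R,2S,7R,8aR)-7-hydroxy-1,8a-dimethyl-6-oxo-1,2,6,7,8,8a-hexahydronaphthalen-2-yl (2E,4E,6S)-6-hydroxy-6-methylocta-2,4-dienoate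
Conditions: HF·pyridine, pyridine, THF, 0 °C to rt
Reagents that add atoms: none
Why: Fluoride-mediated cleavage of both silyl ethers (tertiary TES and α-keto secondary TBS) under buffered, non-basic conditions releases the target without acyl migration or epimerization.

**Compound list**

1 | 4-(2-hydroxyethoxy)phenol | OCCOc1ccc(O)cc1 | starting material
2 | 1,4-dioxaspiro[4.5]deca-6,9-dien-8-one | O=C1C=CC2(C=C1)OCCO2 | intermediate
3 | (R)-10-methyl-1,4-dioxaspiro[4.5]dec-6-en-8-one | C[C@@H]1CC(=O)C=CC12OCCO2 | intermediate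
4 | lithium (R)-10-methyl-1,4-dioxaspiro[4.5]deca-6,8-dien-8-olate | C[C@@H]1C=C(O[Li])C=CC12OCCO2 | intermediate (not isolated)
5 | (9R,10R)-9,10-dimethyl-1,4-dioxaspiro[4.5]dec-6-en-8-one (trans) | O1CCOC12C=CC(=O)[C@H](C)[C@H]2C | intermediate
6 | (6R,7R)-6,7-dimethyl-1,4-dioxaspiro[4.5]decan-8-one | O1CCOC12CCC(=O)[C@H](C)[C@H]2C | intermediate
7 | (R)-1-phenylethylamine | C[C@@H](N)c1ccccc1 | starting material
8 | but-3-en-2-one (methyl vinyl ketone) | C=CC(C)=O | starting material
9 | (6R,7R)-6,7-dimethyl-N-[(R)-1-phenylethyl]-1,4-dioxaspiro[4.5]decan-8-imine | O1CCOC12CCC(=N[C@H](C)c3ccccc3)[C@H](C)[C@H]2C | intermediate (not isolated)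
10 | 4-[(6R,7R)-6,7-dimethyl-8-{[(R)-1-phenylethyl]imino}-1,4-dioxaspiro[4.5]decan-7-yl]butan-2-one | O1CCOC12CCC(=N[C@H](C)c3ccccc3)[C@](C)(CCC(C)=O)[C@H]2C | intermediate (not isolated)
11 | (6R,7R)-6,7-dimethyl-7-(3-oxobutyl)-1,4-dioxaspiro[4.5]decan-8-one | O1CCOC12CCC(=O)[C@](C)(CCC(C)=O)[C@H]2C | intermediate
12 | (4aR,5R,8aS)-6,6-(ethylenedioxy)-8a-hydroxy-4a,5-dimethyloctahydronaphthalen-2(1H)-one (cis-fused ketol) | O1CCOC12CC[C@]3(O)CC(=O)CC[C@]3(C)[C@H]2C | intermediate (not isolated)
13 | (4aR,5R)-6,6-(ethylenedioxy)-4a,5-dimethyl-4,4a,5,6,7,8-hexahydronaphthalen-2(3H)-one | O1CCOC12CCC3=CC(=O)CC[C@]3(C)[C@H]2C | intermediate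
14 | (4aR,5R)-4a,5-dimethyl-4,4a,7,8-tetrahydronaphthalene-2,6(3H,5H)-dione | O=C1CCC2=CC(=O)CC[C@]2(C)[C@H]1C | intermediate
15 | (4aR,5R,6S)-6-hydroxy-4a,5-dimethyl-4,4a,5,6,7,8-hexahydronaphthalen-2(3H)-one | O[C@H]1CCC2=CC(=O)CC[C@]2(C)[C@H]1C | intermediate
16 | (1R,2S,8aR)-1,8a-dimethyl-2,6-bis[(triethylsilyl)oxy]-1,2,3,7,8,8a-hexahydronaphthalene | CC[Si](CC)(CC)O[C@H]1CC=C2C=C(O[Si](CC)(CC)CC)CC[C@]2(C)[C@H]1C | intermediate
17 | (4aR,5R,6S)-4a,5-dimethyl-6-[(triethylsilyl)oxy]-4,4a,5,6-tetrahydronaphthalen-2(3H)-one | CC[Si](CC)(CC)O[C@H]1C=CC2=CC(=O)CC[C@]2(C)[C@H]1C | intermediate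
18 | lithium cross-conjugated enolate of 17 (O–Li on C6, C6=C7) | CC[Si](CC)(CC)O[C@H]1C=CC2=CC(O[Li])=CC[C@]2(C)[C@H]1C | intermediate (not isolated)
19 | (1R,2S,8aR)-6-[(tert-butyldimethylsilyl)oxy]-1,8a-dimethyl-2-[(triethylsilyl)oxy]-1,2,8,8a-tetrahydronaphthalene | CC[Si](CC)(CC)O[C@H]1C=CC2=CC(O[Si](C)(C)C(C)(C)C)=CC[C@]2(C)[C@H]1C | intermediate
20 | silyloxy epoxide of 19 across C6–C7 (epoxide oxygen anti to the C8a methyl, TBSO on C6) | CC[Si](CC)(CC)O[C@H]1C=CC2=C[C@]3(O[Si](C)(C)C(C)(C)C)O[C@@H]3C[C@]2(C)[C@H]1C | intermediate (not isolated)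
21 | (3R,4aR,5R,6S)-3-[(tert-butyldimethylsilyl)oxy]-4a,5-dimethyl-6-[(triethylsilyl)oxy]-4,4a,5,6-tetrahydronaphthalen-2(3H)-one | CC[Si](CC)(CC)O[C@H]1C=CC2=CC(=O)[C@H](O[Si](C)(C)C(C)(C)C)C[C@]2(C)[C@H]1C | intermediate
22 | (3R,4aR,5R,6S)-3-[(tert-butyldimethylsilyl)oxy]-6-hydroxy-4a,5-dimethyl-4,4a,5,6-tetrahydronaphthalen-2(3H)-one | O[C@H]1C=CC2=CC(=O)[C@H](O[Si](C)(C)C(C)(C)C)C[C@]2(C)[C@H]1C | intermediate
23 | ethyl but-2-ynoate | CC#CC(=O)OCC | starting material
24 | ethyl (E)-3-methylpent-2-enoate | CC/C(C)=C/C(=O)OCC | intermediate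
25 | (E)-3-methylpent-2-en-1-ol | CC/C(C)=C/CO | intermediate
26 | [(2S,3S)-3-ethyl-3-methyloxiran-2-yl]methanol | CC[C@]1(C)O[C@H]1CO | intermediate
27 | (2R,3S)-3-ethyl-2-(iodomethyl)-3-methyloxirane | CC[C@]1(C)O[C@H]1CI | intermediate
28 | (S)-3-methylpent-1-en-3-ol | CC[C@](C)(O)C=C | intermediate
29 | (E)-but-2-enal (crotonaldehyde) | C/C=C/C=O | starting material
30 | (2E,4S)-4-hydroxy-4-methylhex-2-enal | CC[C@](C)(O)/C=C/C=O | intermediate
31 | ethyl (triphenylphosphoranylidene)acetate | CCOC(=O)C=P(c1ccccc1)(c1ccccc1)c1ccccc1 | starting material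
32 | ethyl (2E,4E,6S)-6-hydroxy-6-methylocta-2,4-dienoate | CC[C@](C)(O)/C=C/C=C/C(=O)OCC | intermediate
33 | ethyl (2E,4E,6S)-6-methyl-6-[(triethylsilyl)oxy]octa-2,4-dienoate | CC[C@](C)(O[Si](CC)(CC)CC)/C=C/C=C/C(=O)OCC | intermediate
34 | (2E,4E,6S)-6-methyl-6-[(triethylsilyl)oxy]octa-2,4-dienoic acid | CC[C@](C)(O[Si](CC)(CC)CC)/C=C/C=C/C(=O)O | intermediate
35 | (2E,4E,6S)-6-methyl-6-[(triethylsilyl)oxy]octa-2,4-dienoic 2,4,6-trichlorobenzoic anhydride | CC[C@](C)(O[Si](CC)(CC)CC)/C=C/C=C/C(=O)OC(=O)c1c(Cl)cc(Cl)cc1Cl | intermediate (not isolated)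
36 | (1R,2S,7R,8aR)-7-[(tert-butyldimethylsilyl)oxy]-1,8a-dimethyl-6-oxo-1,2,6,7,8,8a-hexahydronaphthalen-2-yl (2E,4E,6S)-6-methyl-6-[(triethylsilyl)oxy]octa-2,4-dienoate | CC[C@](C)(O[Si](CC)(CC)CC)/C=C/C=C/C(=O)O[C@H]1C=CC2=CC(=O)[C@H](O[Si](C)(C)C(C)(C)C)C[C@]2(C)[C@H]1C | intermediate
37 | (1R,2S,7R,8aR)-7-hydroxy-1,8a-dimethyl-6-oxo-1,2,6,7,8,8a-hexahydronaphthalen-2-yl (2E,4E,6S)-6-hydroxy-6-methylocta-2,4-dienoate | CC[C@](C)(O)/C=C/C=C/C(=O)O[C@H]1C=CC2=CC(=O)[C@H](O)C[C@]2(C)[C@H]1C | target

**Totals**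

Total step count: 24.
Longest linear sequence: 15 steps (steps 1–13, then 23 and 24). The second branch is steps 14–22 (9 steps) before the union.

**Steps most likely to fail, with fallbacks**

Step 5 builds a quaternary carbon next to a tertiary one, so rate and diastereoselectivity are uncertain. The fallback sets out from 6. It is converted with TMSCl, NaI and Et3N in MeCN into the more substituted (thermodynamic) silyl enol ether, trimethyl{[(6R)-6,7-dimethyl-1,4-dioxaspiro[4.5]dec-7-en-8-yl]oxy}silane F1. F1 is added to 8 in a Mukaiyama–Michael reaction (Tf2NH 2 mol %, CH2Cl2, −78 °C) and aqueous work-up cleaves the new silyl enol ether. This gives 11, where the route resumes at step 6.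

Step 9, with its follow-up step 10, depends on the silyl triflate giving the through-conjugated rather than the cross-conjugated dienol ether. The fallback sets out from 15. It is dehydrogenated directly through its dienol with chloranil (tetrachloro-1,4-benzoquinone, 1.5 equiv) in refluxing t-BuOH to give the hydroxy dienone (4aR,5R,6S)-6-hydroxy-4a,5-dimethyl-4,4a,5,6-tetrahydronaphthalen-2(3H)-one F2. F2 is silylated (TESOTf, 2,6-lutidine, CH2Cl2, −78 °C) to give 17, where the route resumes at step 11.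

Step 23 acylates a hindered axial allylic alcohol with a dienoic acid that can isomerize under DMAP. The fallback sets out from 22 and 30 and builds the dienoate on the core instead. 22 is esterified with the small (diethoxyphosphoryl)acetic acid (DCC, DMAP, CH2Cl2) to give the phosphonoacetate (1R,2S,7R,8aR)-7-[(tert-butyldimethylsilyl)oxy]-1,8a-dimethyl-6-oxo-1,2,6,7,8,8a-hexahydronaphthalen-2-yl 2-(diethoxyphosphoryl)acetate F3. 30 is silylated (TESOTf, 2,6-lutidine) to the protected enal (2E,4S)-4-methyl-4-[(triethylsilyl)oxy]hex-2-enal F4. A Masamune–Roush Horner–Wadsworth–Emmons olefination of F3 with F4 (LiCl, DBU, MeCN, rt) forms the (2E) alkene and gives 36, where the route resumes at step 24.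

**Further compounds**

F1 | step 5 | trimethyl{[(6R)-6,7-dimethyl-1,4-dioxaspiro[4.5]dec-7-en-8-yl]oxy}silane | C[C@@H]1C(C)=C(O[Si](C)(C)C)CCC12OCCO2
F2 | step 9 | (4aR,5R,6S)-6-hydroxy-4a,5-dimethyl-4,4a,5,6-tetrahydronaphthalen-2(3H)-one | O[C@H]1C=CC2=CC(=O)CC[C@]2(C)[C@H]1C
F3 | step 23 | (1R,2S,7R,8aR)-7-[(tert-butyldimethylsilyl)oxy]-1,8a-dimethyl-6-oxo-1,2,6,7,8,8a-hexahydronaphthalen-2-yl 2-(diethoxyphosphoryl)acetate | CCOP(=O)(CC(=O)O[C@H]1C=CC2=CC(=O)[C@H](O[Si](C)(C)C(C)(C)C)C[C@]2(C)[C@H]1C)OCC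
F4 | step 23 | (2E,4S)-4-methyl-4-[(triethylsilyl)oxy]hex-2-enal | CC[C@](C)(O[Si](CC)(CC)CC)/C=C/C=O
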